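**Plan**

- Retrosynthetic cuts, in order: the C6–OMe bond (an epimerisable peroxyketal carbon), the ester O–CH3 bond, the ring O–C3 bond of the 1,2-dioxine, the C6–OOH bond, the C2–C3 and C1–O bonds of a β-lactone (ketene + aldehyde), and the acyl–alkyne bond C5–C6.
- Enabling feature: the ring oxygen on C3 stands β to the ester carbon C1, so C3–C2–C1 can be folded back into an oxetan-2-one. Its strained, allylic C3–O bond is held by the Z C4=C5 alkene beside a hydroperoxy ketal at C6.
- Forward: acyl–alkyne coupling builds the C22 chain, then ketal, ynal and asymmetric ketene–aldehyde cyclocondensation give the β-lactone. Lindlar reduction gives the Z alkene and H2O2 exchange gives the hydroperoxy ketal.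
- The only ring, the 3,6-dihydro-1,2-dioxine, is closed last: the peroxy anion opens the β-lactone at C3 with strain release, and the carboxylate set free is methylated in the same flask.
- Stereochemistry: C3 (S) comes from SN2 inversion of the 4R lactone centre set by the alkaloid catalyst. C6 (S) is settled by acid equilibration of the peroxyketal in methanol, with separation and recycling of the 6R epimer.

Key step: step 7

Assumptions: O-trimethylsilylquinine is taken to give the 4R lactone from ynal 5 by analogy with other aldehydes (if the sense is reversed, O-trimethylsilylquinidine replaces it); heptadecanoyl chloride is bought or made from heptadecanoic acid.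

**Route**

Step 1
Reactants: 1 heptadecanoyl chloride; 2 2-(prop-2-yn-1-yloxy)tetrahydro-2H-pyran
Product: 3 1-(tetrahydro-2H-pyran-2-yloxy)icos-2-yn-4-one
Conditions: PdCl2(PPh3)2 (2 mol%), CuI (4 mol%), Et3N (1.2 equiv), THF, rt
Reagents that add atoms: none
Why: Acyl Sonogashira coupling of an acid chloride with a terminal alkyne gives the ynone directly, and the THP acetal is inert to the amine base.

Step 2
Reactants: 3 1-(tetrahydro-2H-pyran-2-yloxy)icos-2-yn-4-one
Product: 4 4,4-dimethoxyicos-2-yn-1-ol
Conditions: HC(OMe)3 (3 equiv), TsOH·H2O (5 mol%), MeOH, rt; NaHCO3 work-up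
Reagents that add atoms: trimethyl orthoformate COC(OC)OC; methanol CO
Why: Acid-catalysed ketalisation driven by the orthoformate converts the ynone into its dimethyl ketal, and the same acidic methanol transfers the THP group to methanol, freeing the propargylic alcohol in one operation.

Step 3
Reactants: 4 4,4-dimethoxyicos-2-yn-1-ol
Product: 5 4,4-dimethoxyicos-2-ynal
Conditions: activated MnO2 (15 equiv), CH2Cl2, rt
Reagents that add atoms: none
Why: MnO2 oxidation of a propargylic alcohol stops at the ynal and is neutral, so the acid-labile ketal should survive.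

Step 4
Reactants: 5 4,4-dimethoxyicos-2-ynal
Product: 6 (4R)-4-(3,3-dimethoxynonadec-1-yn-1-yl)oxetan-2-one
Conditions: acetyl chloride (2 equiv), iPr2NEt (2.5 equiv), O-trimethylsilylquinine (10 mol%), LiClO4 (0.5 equiv), Et2O/CH2Cl2, −78 °C
Reagents that add atoms: acetyl chloride CC(=O)Cl
Why: Catalytic asymmetric acyl halide–aldehyde cyclocondensation (formal ketene–aldehyde [2+2]): ketene made in situ is turned by the silylated alkaloid into a chiral ammonium enolate that adds to the LiClO4-activated ynal and lactonises, the alkaloid shielding one aldehyde face so that C4 of the oxetanone (the future C3) is set as R.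

Step 5
Reactants: 6 (4R)-4-(3,3-dimethoxynonadec-1-yn-1-yl)oxetan-2-one
Product: 7 (4R)-4-[(1Z)-3,3-dimethoxynonadec-1-en-1-yl]oxetan-2-one
Conditions: H2 (1 atm), Lindlar catalyst (Pd on CaCO3 poisoned with Pb(OAc)2), quinoline, EtOAc, 0 °C, stopped after 1 equiv H2
Reagents that add atoms: none
Why: Lindlar semi-hydrogenation delivers both hydrogens to one face of the alkyne and so gives the Z C4=C5 alkene that will lie inside the dioxine ring; quinoline and low temperature limit over-reduction and hydrogenolysis of the allylic C–O bond.

Step 6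
Reactants: 7 (4R)-4-[(1Z)-3,3-dimethoxynonadec-1-en-1-yl]oxetan-2-one
Product: 8 (4R)-4-[(1Z)-3-hydroperoxy-3-methoxynonadec-1-en-1-yl]oxetan-2-one (both epimers at the peroxyketal carbon)
Conditions: H2O2 (anhydrous, ca. 2 M in Et2O, 4 equiv), CSA (10 mol%), CH2Cl2, −20 → 0 °C; NaHCO3 work-up
Reagents that add atoms: hydrogen peroxide OO
Why: Acid-catalysed ketal–hydroperoxide exchange (perhydrolysis of a dimethyl ketal): the allylic oxocarbenium ion is captured at C6 by H2O2 to give the α-methoxy hydroperoxide; the new centre is not controlled and need not be, since C6 is equilibrated in step 8.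

Step 7
Reactants: 8 (4R)-4-[(1Z)-3-hydroperoxy-3-methoxynonadec-1-en-1-yl]oxetan-2-one
Product: 11 methyl 2-[(3S)-6-hexadecyl-6-methoxy-3,6-dihydro-1,2-dioxin-3-yl]acetate (both C6 epimers), via potassium peroxide salt 9 (not isolated), via potassium carboxylate 10 (not isolated)
Conditions: KN(SiMe3)2 (1.0 equiv), THF/DMF (4:1), 0.005 M, −60 → 0 °C; then MeI (3 equiv), 0 °C → rt
Reagents that add atoms: iodomethane CI
Why: Proposed new method: deprotonation of the α-methoxy hydroperoxide (far more acidic than any C–H present) gives peroxy anion 9, whose terminal oxygen attacks C3, the alkyl carbon of the oxetan-2-one, from the side opposite the C3–O(acyl) bond, so that some 20 kcal/mol of four-ring strain is released and a carboxylate leaves; the closest known reaction types are the SN2 alkyl–oxygen opening of β-lactones by azide, thiolate, halide and cuprate nucleophiles and the alkylation of α-alkoxy hydroperoxide anions by secondary sulfonates and by oxetanes. The 1,2-dioxine is closed in the 6-exo-tet mode, the breaking C–O bond lying outside the new ring. C3 is the only centre touched and is set as S by inversion of the 4R lactone centre, while C6 passes through unchanged as both epimers. The step needs alkyl C–O rather than acyl C–O cleavage, and the substrate secures it: attack at the lactone carbonyl would require an eight-membered cyclic perester and SN2' attack at C5 a dioxetane, whereas the Z C4=C5 alkene holds the peroxy anion within reach of C3 and its π system, aligned with the breaking allylic C–O bond, lowers the SN2 barrier. One equivalent of base leaves only the weakly basic carboxylate 10 once the ring is closed, which protects C3–H from Kornblum–DeLaMare cleavage, and methyl iodide then esterifies 10 in the same flask.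

Step 8
Reactants: 11 methyl 2-[(3S)-6-hexadecyl-6-methoxy-3,6-dihydro-1,2-dioxin-3-yl]acetate (both C6 epimers)
Product: 12 6-epi-chondrillin, methyl 2-[(3S,6S)-6-hexadecyl-6-methoxy-3,6-dihydro-1,2-dioxin-3-yl]acetate
Conditions: CSA (10 mol%), MeOH, 0 °C → rt; Et3N quench; chromatography, the 6R epimer resubmitted
Reagents that add atoms: methanol CO
Why: Acid-catalysed ketal exchange of a cyclic peroxyketal in methanol: reversible loss of methanol gives the ring-conjugated peroxycarbenium ion and re-addition equilibrates C6 while C3 is untouched; the 3,6-cis epimer 12, with OMe pseudoaxial (anomeric effect) and the C3 side chain pseudoequatorial, should be favoured, though perhaps only modestly, hence the separation and recycling.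

**Compound list**

1 | heptadecanoyl chloride | CCCCCCCCCCCCCCCCC(=O)Cl | starting material
2 | 2-(prop-2-yn-1-yloxy)tetrahydro-2H-pyran | C#CCOC1CCCCO1 | starting material
3 | 1-(tetrahydro-2H-pyran-2-yloxy)icos-2-yn-4-one | CCCCCCCCCCCCCCCCC(=O)C#CCOC1CCCCO1 | intermediate
4 | 4,4-dimethoxyicos-2-yn-1-ol | CCCCCCCCCCCCCCCCC(OC)(OC)C#CCO | intermediate
5 | 4,4-dimethoxyicos-2-ynal | CCCCCCCCCCCCCCCCC(OC)(OC)C#CC=O | intermediate
6 | (4R)-4-(3,3-dimethoxynonadec-1-yn-1-yl)oxetan-2-one | CCCCCCCCCCCCCCCCC(OC)(OC)C#C[C@H]1CC(=O)O1 | intermediate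
7 | (4R)-4-[(1Z)-3,3-dimethoxynonadec-1-en-1-yl]oxetan-2-one | CCCCCCCCCCCCCCCCC(OC)(OC)/C=C\[C@H]1CC(=O)O1 | intermediate
8 | (4R)-4-[(1Z)-3-hydroperoxy-3-methoxynonadec-1-en-1-yl]oxetan-2-one, both epimers at the peroxyketal carbon | CCCCCCCCCCCCCCCCC(OC)(OO)/C=C\[C@H]1CC(=O)O1 | intermediate
9 | potassium peroxide salt of 8 | CCCCCCCCCCCCCCCCC(OC)(O[O-])/C=C\[C@H]1CC(=O)O1.[K+] | intermediate
10 | potassium 2-[(3S)-6-hexadecyl-6-methoxy-3,6-dihydro-1,2-dioxin-3-yl]acetate, both C6 epimers | CCCCCCCCCCCCCCCCC1(OC)C=C[C@H](CC(=O)[O-])OO1.[K+] | intermediate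
11 | methyl 2-[(3S)-6-hexadecyl-6-methoxy-3,6-dihydro-1,2-dioxin-3-yl]acetate, both C6 epimers | CCCCCCCCCCCCCCCCC1(OC)C=C[C@H](CC(=O)OC)OO1 | intermediate
12 | 6-epi-chondrillin, methyl 2-[(3S,6S)-6-hexadecyl-6-methoxy-3,6-dihydro-1,2-dioxin-3-yl]acetate | CCCCCCCCCCCCCCCC[C@@]1(OC)C=C[C@H](CC(=O)OC)OO1 | target

**Count and risks**

Total step count: 8. Longest linear sequence: 8 steps (from 1 to 12).

Steps most likely to fail:

1. Step 7 (Proposed new method). The peroxy anion may add to the lactone carbonyl of a second molecule and give oligomeric peresters. The lactone may ionise or eliminate to the dienoic acid faster than it is displaced. The closed dioxine may be cleaved by base at C3–H. The fallback uses known chemistry, with conjugate addition in place of displacement and enantiomer separation in place of stereospecific inversion. It sets out from 5. A Wittig reaction with methyl (triphenylphosphoranylidene)acetate in CH2Cl2 should give methyl (2E)-6,6-dimethoxydocos-2-en-4-ynoate F1. Lindlar semi-hydrogenation should give methyl (2E,4Z)-6,6-dimethoxydocosa-2,4-dienoate F2. Exchange with H2O2 and catalytic CSA as in step 6 should give methyl (2E,4Z)-6-hydroperoxy-6-methoxydocosa-2,4-dienoate F3. Et2NH in CF3CH2OH should then close the ring by intramolecular peroxy-Michael addition to give methyl 2-(6-hexadecyl-6-methoxy-3,6-dihydro-1,2-dioxin-3-yl)acetate (all four stereoisomers) F4. Chromatography on a chiral stationary phase separates the 3S isomers, and the fallback comes back to the route at 11.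

2. Step 6. The allylic oxocarbenium ion may undergo Z to E isomerisation, may be captured by the lactone ring oxygen across the Z alkene, or may exchange twice to the geminal dihydroperoxide. The fallback moves the exchange to the linear alkyne stage, where neither isomerisation nor participation is possible, and masks the hydroperoxide during the reduction. It sets out from 6. H2O2 and catalytic CSA should give (4R)-4-(3-hydroperoxy-3-methoxynonadec-1-yn-1-yl)oxetan-2-one F5. Et3SiCl and imidazole should give (4R)-4-{3-methoxy-3-[(triethylsilyl)peroxy]nonadec-1-yn-1-yl}oxetan-2-one F6. Lindlar semi-hydrogenation, which the silyl peroxide is expected to tolerate on the poisoned catalyst, should give (4R)-4-{(1Z)-3-methoxy-3-[(triethylsilyl)peroxy]nonadec-1-en-1-yl}oxetan-2-one F7. HF·pyridine in THF at 0 °C removes the silyl group, and the fallback comes back to the route at 8.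

3. Step 5. Over-reduction may occur, or the palladium may cleave the propargylic or allylic C–O bond of the lactone by hydrogenolysis or by ionisation on zerovalent palladium. The fallback sets the Z alkene before the lactone exists. It sets out from 4. Lindlar semi-hydrogenation should give (2Z)-4,4-dimethoxyicos-2-en-1-ol F8. MnO2 in CH2Cl2 at 0 °C, kept cold to avoid Z to E isomerisation, should give (2Z)-4,4-dimethoxyicos-2-enal F9. The cyclocondensation of step 4 applied to F9 then gives the Z-alkenyl lactone, and the fallback comes back to the route at 7.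

**Further compounds**

F1 | step 7 | methyl (2E)-6,6-dimethoxydocos-2-en-4-ynoate | CCCCCCCCCCCCCCCCC(OC)(OC)C#C/C=C/C(=O)OC
F2 | step 7 | methyl (2E,4Z)-6,6-dimethoxydocosa-2,4-dienoate | CCCCCCCCCCCCCCCCC(OC)(OC)/C=C\C=C\C(=O)OC
F3 | step 7 | methyl (2E,4Z)-6-hydroperoxy-6-methoxydocosa-2,4-dienoate | CCCCCCCCCCCCCCCCC(OC)(OO)/C=C\C=C\C(=O)OC
F4 | step 7 | methyl 2-(6-hexadecyl-6-methoxy-3,6-dihydro-1,2-dioxin-3-yl)acetate, all four stereoisomers | CCCCCCCCCCCCCCCCC1(OC)C=CC(CC(=O)OC)OO1
F5 | step 6 | (4R)-4-(3-hydroperoxy-3-methoxynonadec-1-yn-1-yl)oxetan-2-one | CCCCCCCCCCCCCCCCC(OC)(OO)C#C[C@H]1CC(=O)O1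
F6 | step 6 | (4R)-4-{3-methoxy-3-[(triethylsilyl)peroxy]nonadec-1-yn-1-yl}oxetan-2-one | CCCCCCCCCCCCCCCCC(OC)(OO[Si](CC)(CC)CC)C#C[C@H]1CC(=O)O1
F7 | step 6 | (4R)-4-{(1Z)-3-methoxy-3-[(triethylsilyl)peroxy]nonadec-1-en-1-yl}oxetan-2-one | CCCCCCCCCCCCCCCCC(OC)(OO[Si](CC)(CC)CC)/C=C\[C@H]1CC(=O)O1
F8 | step 5 | (2Z)-4,4-dimethoxyicos-2-en-1-ol | CCCCCCCCCCCCCCCCC(OC)(OC)/C=C\CO
F9 | step 5 | (2Z)-4,4-dimethoxyicos-2-enal | CCCCCCCCCCCCCCCCC(OC)(OC)/C=C\C=O
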